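Readings and results were generated by integration for an exercise, noise included.

Should the next flask be charged as written, or does it need more free catalyst before I commit the starting material?

* the species that holds most of what was charged as starting material, at 2.5 d (starting material / side product / target)
* the largest share itself, whichever of these holds it, in percent of the starting material charged

common to all: stray impurity 9.1 µM

| flask | starting material | protic impurity | free catalyst | remark | time |
|---|---|---|---|---|---|
| Tuesday's | 0.0050 M | 2 mM | 0.25 mol% | run made earlier |  |
| Friday's | 0.0075 M | 2 mM | 0.25 mol% | run made earlier |  |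
| Saturday's | 0.010 M | 2 mM | 0.5 mol% | run made earlier |  |
| flask | 0.010 M | 2.00 mM | 0.25 mol% |  | 2.5 d |

| run | time / h | target / % | starting material / % | side product / % |
|---|---|---|---|---|
| Tuesday's | 4.00 | 3 | 96 | 2 |
| Tuesday's | 8.00 | 5 | 93 | 6 |
| Tuesday's | 20.0 | 6 | 80 | 10 |
| Tuesday's | 50.0 | 12 | 67 | 20 |
| Friday's | 6.00 | 4 | 90 | 3 |
| Friday's | 15.0 | 10 | 77 | 4 |
| Friday's | 30.0 | 21 | 61 | 13 |
| Friday's | 50.0 | 32 | 46 | 17 |
| Saturday's | 4.00 | 14 | 87 | 3 |
| Saturday's | 8.00 | 27 | 69 | 4 |
| Saturday's | 20.0 | 50 | 43 | 8 |
| Saturday's | 50.0 | 79 | 8 | 9 |

(readings scatter by 1.5 percentage points)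

I judge this by the working catalyst, which I define as c(free catalyst) as charged minus c(stray impurity). In this flask it is 0.0159 mM, in Tuesday's run 0.00340 mM and in Saturday's 0.0409 mM.

Dividing target gained per hour by the mean fraction of starting material gives a pseudo-first-order constant. I read 0.00287 h⁻¹ on Tuesday and 0.0399 h⁻¹ on Saturday, a rise of 1.14 powers of ten. The charged catalyst rises by 0.602 powers and the working catalyst by 1.08, so I scale the constant with the working catalyst.

For this flask that gives 0.0155 h⁻¹. Side product, read the same way from Friday's run, forms at 0.00466 h⁻¹. After 2.5 d I reckon 29.8% starting material and 54.0% target, so target should lead by more than the scatter, and I charge the flask as written.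

The forecast also says target, at 55%, with part of the catalyst “poisoned by the stray impurity”; my figure is slightly lower.

The flask gives target at 50.8%, with starting material at 28.4% and side product at 15.9%.

    starting material → side product (k = 1.30 × 10⁻⁶ s⁻¹)
    free catalyst + stray impurity → spent catalyst (k = 82.0 M⁻¹ s⁻¹)
    starting material + free catalyst → free catalyst + target (k = 0.260 M⁻¹ s⁻¹)
    starting material + protic impurity → quenched substrate (k = 2.30 × 10⁻⁴ M⁻¹ s⁻¹)

In this flask at 2.50 d, free catalyst stands at 63.6% of its charge and spent catalyst at 36.4%; the free part is 0.0159 mM, against my working catalyst of 0.0159 mM. The neighbouring flask with 0.025 M starting material, at the same loading and time, has a working catalyst of 0.0534 mM. Scaling gives 0.0521 h⁻¹ for that flask, and with the side product's constant I reckon 3.32% starting material left in it. That flask holds 3.5% starting material and 86.1% target.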